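Rings: A = trioxygenated ring on the carbinol carbon; B = para-linked ring; C = ring with CH2 at C1, ether O at C2, OH at C3; D = meta-linked ring with CH2 at C1, ether carbon C3, and C6 (para to C3, ortho to C1).
Cuts, in retrosynthetic order: the O-benzyl and ketal C–O bonds; a helper C6–S bond on ring D; the ring C C2–O to ring D C3 ether bond (opens the 18-membered ring); the C(=O)–CH2 bond between ring A and ring D; the ring B–CH=CH–ring C bond; the ring A O–ring B C ether bond.
Enabling feature: C1 and C3 of ring D are meta, so the single carbon C6 is ortho to the benzylic carbon and para to the ether carbon. One p-tolylsulfinyl group on C6 therefore acidifies the C1 methyl (acylation by the ring A ester), directs the ketone reduction, and activates C3–F for attack by the ring C C2 phenoxide; C6 is C–H in the target, so the group leaves by sulfoxide–lithium exchange.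
Forward order: ring A–O–ring B ether (SNAr), ring B–CH2CH2–ring C (Wittig, hydrogenation), ring A–CO–CH2–ring D (acylation), carbinol, 18-membered ring (SNAr), desulfinylation, hydrogenolysis of benzyl ether and ketal.
Stereochemistry: the single (S)-carbinol centre is relayed from the sulfur stereocentre of menthyl p-toluenesulfinate by chelation-controlled hydride reduction; no later step touches it.

Key step: step 11

Assumption: the sulfinate enantiomer in step 8 is chosen to deliver the (S)-carbinol in step 10.

Step 1
Reactants: 1 methyl gallate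
Product: 2 methyl 7-hydroxy-2,2-diphenyl-1,3-benzodioxole-5-carboxylate
Conditions: Ph2CCl2 (1.2 equiv), neat, 180 °C
Reagents that add atoms: dichlorodiphenylmethane ClC(Cl)(c1ccccc1)c1ccccc1
Why: Ketalisation of a catechol by a gem-dichloride; only a vicinal OH pair can close the five-membered ring and the two pairs of the symmetric triol are equivalent, so exactly one phenol (the later ring A ether oxygen) should stay free.

Step 2
Reactants: 2 methyl 7-hydroxy-2,2-diphenyl-1,3-benzodioxole-5-carboxylate; 3 4-fluorobenzaldehyde
Product: 4 methyl 7-(4-formylphenoxy)-2,2-diphenyl-1,3-benzodioxole-5-carboxylate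
Conditions: K2CO3, DMF, 110 °C
Reagents that add atoms: none
Why: SNAr (addition–elimination) of the phenoxide on a fluoroarene activated by the para formyl group should form the ring A–O–ring B ether and leave the aldehyde for the bibenzyl bridge.

Step 3
Reactants: 5 2,3-dihydroxybenzaldehyde
Product: 6 3-(benzyloxy)-2-hydroxybenzaldehyde
Conditions: NaH (2.1 equiv), DMSO, rt; BnBr (1.0 equiv); then 1 M HCl
Reagents that add atoms: benzyl bromide BrCc1ccccc1
Why: Williamson etherification of the dianion, in which the C2 phenoxide is conjugated with and chelated to the ortho formyl group, so the C3 phenoxide is the more nucleophilic and should be the one alkylated.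

Step 4
Reactants: 6 3-(benzyloxy)-2-hydroxybenzaldehyde
Product: 7 2-(benzyloxy)-6-(hydroxymethyl)phenol
Conditions: NaBH4, MeOH–THF, 0 °C
Reagents that add atoms: none
Why: Borohydride reduction of an aryl aldehyde to the benzylic alcohol, with no other reducible group present.

Step 5
Reactants: 7 2-(benzyloxy)-6-(hydroxymethyl)phenol
Product: 8 [3-(benzyloxy)-2-hydroxybenzyl]triphenylphosphonium bromide
Conditions: PPh3·HBr, MeCN, reflux
Reagents that add atoms: triphenylphosphine hydrobromide [Br-].c1ccc(cc1)[PH+](c1ccccc1)c1ccccc1
Why: Phosphonium salt formation from an ortho-hydroxybenzyl alcohol, whose acid-promoted ionisation (quinone-methide-like cation) and capture by PPh3 should give the salt directly with the phenol left free.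

Step 6
Reactants: 4 methyl 7-(4-formylphenoxy)-2,2-diphenyl-1,3-benzodioxole-5-carboxylate; 8 [3-(benzyloxy)-2-hydroxybenzyl]triphenylphosphonium bromide
Product: 10 methyl 7-(4-{2-[3-(benzyloxy)-2-hydroxyphenyl]ethenyl}phenoxy)-2,2-diphenyl-1,3-benzodioxole-5-carboxylate (E/Z mixture), via phenoxide ylide 9 (not isolated)
Conditions: 8, LiN(SiMe3)2 (2.2 equiv), THF, −78 to 0 °C; then 4, 0 °C to rt; 1 M HCl work-up
Reagents that add atoms: none
Why: Wittig olefination with a semi-stabilised benzylic ylide (the second equivalent of base covers the phenol); the non-nucleophilic amide base spares the ester, and the alkene geometry is irrelevant because the double bond is saturated next.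

Step 7
Reactants: 10 stilbene ester (E/Z mixture)
Product: 11 methyl 7-(4-{2-[3-(benzyloxy)-2-hydroxyphenyl]ethyl}phenoxy)-2,2-diphenyl-1,3-benzodioxole-5-carboxylate
Conditions: H2 (1 atm), 10% Pd/C, Ph2S (0.01 equiv), EtOAc, rt
Reagents that add atoms: none
Why: Catalytic hydrogenation of the stilbene C=C on sulfide-moderated palladium, which should saturate the olefin without hydrogenolysis of the O-benzyl or ketal C–O bonds.

Step 8
Reactants: 12 1-bromo-4-fluoro-2-methylbenzene; 13 menthyl 4-methylbenzenesulfinate (enantiomer giving (1S)-18)
Product: 15 4-fluoro-2-methylphenyl 4-methylphenyl sulfoxide, via aryl Grignard reagent 14 (not isolated)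
Conditions: Mg, THF, reflux; then added to 13, THF–toluene, 0 °C; 1 M HCl work-up
Reagents that add atoms: none
Why: Andersen sulfoxide synthesis, in which the Grignard reagent displaces menthoxide at sulfur with inversion, so the sulfinate should give one sulfoxide enantiomer.

Step 9
Reactants: 11 bibenzyl methyl ester; 15 4-fluoro-2-methylphenyl 4-methylphenyl sulfoxide
Product: 17 1-[7-(4-{2-[3-(benzyloxy)-2-hydroxyphenyl]ethyl}phenoxy)-2,2-diphenyl-1,3-benzodioxol-5-yl]-2-[5-fluoro-2-(4-methylbenzenesulfinyl)phenyl]ethan-1-one, via benzylic lithium reagent 16 (not isolated)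
Conditions: 15 (2.2 equiv), LiN(iPr)2 (2.2 equiv), THF, −78 °C; then lithium phenoxide of 11 (11, LiN(iPr)2 1.05 equiv, THF), −78 to −40 °C; AcOH quench
Reagents that add atoms: none
Why: Lateral (benzylic) lithiation ortho to the sulfinyl group followed by Claisen-type acylation by the methyl ester; the second equivalent of carbanion converts the ketone into its enolate, which should prevent double addition, and the excess of 15 is recoverable.

Step 10
Reactants: 17 δ-keto sulfoxide
Product: 18 (1S)-1-[7-(4-{2-[3-(benzyloxy)-2-hydroxyphenyl]ethyl}phenoxy)-2,2-diphenyl-1,3-benzodioxol-5-yl]-2-[5-fluoro-2-(4-methylbenzenesulfinyl)phenyl]ethan-1-ol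
Conditions: Yb(OTf)3 (1.2 equiv), iBu2AlH (3.5 equiv), THF, −78 °C
Reagents that add atoms: none
Why: Sulfinyl-directed hydride reduction of a δ-keto sulfoxide (1,5-asymmetric induction), in which Yb(OTf)3 bridges the sulfinyl and carbonyl oxygens in a rigid chelate and iBu2AlH delivers hydride to the carbonyl face remote from the p-tolyl group, so the chosen sulfur configuration should set the (S)-carbinol.

Step 11
Reactants: 18 (1S)-δ-hydroxy sulfoxide
Product: 19 macrocyclic sulfoxide, the 18-membered diaryl ether in which the ring C C2 oxygen is bonded to ring D C3 (fluoride lost; (S)-carbinol, sulfinyl group, benzyl ether and ketal retained)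
Conditions: Cs2CO3 (4 equiv), DMSO, 0.003 M, 120 °C
Reagents that add atoms: none
Why: Cs2CO3 turns the only free phenol, the ring C C2–OH, into its phenoxide, which adds to ring D C3 to give a Meisenheimer anion whose charge lies on C6 and is stabilised by the sulfinyl group, and loss of fluoride then gives the diaryl ether (SNAr, addition–elimination). The closest known reaction type is the acceptor-activated SNAr macro-etherification of aryl fluorides by phenoxides used for macrocyclic diaryl ethers, together with the displacement of fluoride para to a sulfinyl group by phenoxides. The 18-membered ring closes in a formally 18-exo-trig addition to the C3=C4 bond of ring D followed by rearomatisation. No stereocentre is formed; the carbinol has no acidifying neighbour and the diaryl sulfoxide is configurationally stable at this temperature, so both should survive. Three selectivities are needed: the inner catechol oxygen reacts because the outer one (C3–O) is benzylated; the phenoxide reacts and not the secondary alkoxide because carbonate does not deprotonate the alcohol and the carbinol oxygen cannot reach C3; and ring closure should win over oligomerisation through high dilution and because C3 is the only carbon with both a nucleofuge and para activation.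

Step 12
Reactants: 19 macrocyclic sulfoxide
Product: 21 protected macrocycle (ring D C6–H; (S)-carbinol, ring C benzyl ether and ring A diphenylmethylene ketal retained), via dilithio alkoxide aryllithium 20 (not isolated)
Conditions: t-BuLi (3.5 equiv), THF, −78 °C, 10 min; AcOH quench at −78 °C
Reagents that add atoms: none
Why: Sulfoxide–lithium exchange, in which t-BuLi (after deprotonating the carbinol) attacks sulfur and the sulfurane should expel the ortho-substituted ring D carbon as an alkoxide-chelated aryllithium that is protonated to the C6–H of the target, far faster at −78 °C than any metalation of the ethers.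

Step 13
Reactants: 21 protected macrocycle
Product: 22 target, the (S)-configured 18-membered marchantin-type bis(bibenzyl) carbinol with free catechol on ring A and free phenol on ring C
Conditions: H2 (1 atm), 10% Pd/C, EtOAc–MeOH, rt, neutral, stopped after uptake of 3 equiv H2
Reagents that add atoms: none
Why: Hydrogenolysis of the O-benzyl ether and the diphenylmethylene ketal (benzylic C–O cleavage) under neutral conditions, where a secondary benzylic alcohol should be cleaved much more slowly and, with no acid or base present, the para-hydroxybenzylic carbinol is neither ionised nor epimerised.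

Compound list
1 | methyl gallate | COC(=O)c1cc(O)c(O)c(O)c1 | starting material
2 | methyl 7-hydroxy-2,2-diphenyl-1,3-benzodioxole-5-carboxylate | COC(=O)c1cc(O)c2OC(c3ccccc3)(c3ccccc3)Oc2c1 | intermediate
3 | 4-fluorobenzaldehyde | O=Cc1ccc(F)cc1 | starting material
4 | methyl 7-(4-formylphenoxy)-2,2-diphenyl-1,3-benzodioxole-5-carboxylate | COC(=O)c1cc(Oc2ccc(C=O)cc2)c2OC(c3ccccc3)(c3ccccc3)Oc2c1 | intermediate
5 | 2,3-dihydroxybenzaldehyde | O=Cc1cccc(O)c1O | starting material
6 | 3-(benzyloxy)-2-hydroxybenzaldehyde | O=Cc1cccc(OCc2ccccc2)c1O | intermediate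
7 | 2-(benzyloxy)-6-(hydroxymethyl)phenol | OCc1cccc(OCc2ccccc2)c1O | intermediate
8 | [3-(benzyloxy)-2-hydroxybenzyl]triphenylphosphonium bromide | [Br-].Oc1c(OCc2ccccc2)cccc1C[P+](c1ccccc1)(c1ccccc1)c1ccccc1 | intermediate
9 | lithium phenoxide ylide derived from 8 | [Li+].[O-]c1c(OCc2ccccc2)cccc1C=P(c1ccccc1)(c1ccccc1)c1ccccc1 | intermediate
10 | stilbene ester (E/Z mixture, E isomer drawn) | COC(=O)c1cc(Oc2ccc(/C=C/c3cccc(OCc4ccccc4)c3O)cc2)c2OC(c3ccccc3)(c3ccccc3)Oc2c1 | intermediate
11 | bibenzyl methyl ester | COC(=O)c1cc(Oc2ccc(CCc3cccc(OCc4ccccc4)c3O)cc2)c2OC(c3ccccc3)(c3ccccc3)Oc2c1 | intermediate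
12 | 1-bromo-4-fluoro-2-methylbenzene | Cc1cc(F)ccc1Br | starting material
13 | menthyl 4-methylbenzenesulfinate (crystalline diastereomer; hand not drawn here or at sulfur in 15–19) | CC1CCC(C(C1)OS(=O)c1ccc(C)cc1)C(C)C | starting material
14 | (4-fluoro-2-methylphenyl)magnesium bromide | Cc1cc(F)ccc1[Mg]Br | intermediate
15 | 4-fluoro-2-methylphenyl 4-methylphenyl sulfoxide | Cc1ccc(cc1)S(=O)c1ccc(F)cc1C | intermediate
16 | benzylic lithium derivative of 15 | Cc1ccc(cc1)S(=O)c1ccc(F)cc1C[Li] | intermediate
17 | δ-keto sulfoxide | Cc1ccc(cc1)S(=O)c1ccc(F)cc1CC(=O)c1cc(Oc2ccc(CCc3cccc(OCc4ccccc4)c3O)cc2)c2OC(c3ccccc3)(c3ccccc3)Oc2c1 | intermediate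
18 | (1S)-δ-hydroxy sulfoxide | Cc1ccc(cc1)S(=O)c1ccc(F)cc1C[C@H](O)c1cc(Oc2ccc(CCc3cccc(OCc4ccccc4)c3O)cc2)c2OC(c3ccccc3)(c3ccccc3)Oc2c1 | intermediate
19 | macrocyclic sulfoxide | Cc1ccc(cc1)S(=O)c1ccc2cc1C[C@H](O)c1cc(Oc3ccc(CCc4cccc(OCc5ccccc5)c4O2)cc3)c3OC(c4ccccc4)(c4ccccc4)Oc3c1 | intermediate
20 | dilithio alkoxide aryllithium from 19 | [Li]c1ccc2cc1C[C@H](O[Li])c1cc(Oc3ccc(CCc4cccc(OCc5ccccc5)c4O2)cc3)c3OC(c4ccccc4)(c4ccccc4)Oc3c1 | intermediate
21 | protected macrocycle (benzyl ether, diphenylmethylene ketal, (S)-carbinol) | c1cc2cc(c1)C[C@H](O)c1cc(Oc3ccc(CCc4cccc(OCc5ccccc5)c4O2)cc3)c3OC(c4ccccc4)(c4ccccc4)Oc3c1 | intermediate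
22 | target (S)-carbinol triphenol macrocycle | Oc1cc2cc(c1O)Oc1ccc(cc1)CCc1cccc(O)c1Oc1cccc(c1)C[C@@H]2O | target

Total step count: 13. Longest linear sequence: 10 steps (steps 3, 4, 5, 6, 7, 9, 10, 11, 12, 13).

Steps most likely to fail

Step 11. The sulfinyl group is a moderate activator and the phenoxide is flanked on both sides, so ring closure may be too slow and intermolecular etherification or thermal decomposition may take over. The fallback drops the sulfur helper and closes the same bond by copper-mediated coupling. It sets out from 11: treatment with MeNHOMe·HCl and i-PrMgCl (THF, −20 °C) should give the Weinreb amide F1. Addition of commercial (3-bromobenzyl)magnesium bromide (THF, 0 °C, excess to cover the phenol) should give the bromo ketone F2. Noyori transfer hydrogenation with RuCl[(S,S)-TsDPEN](p-cymene) in HCO2H–Et3N should give the (S)-bromo alcohol F3 by catalyst control. Intramolecular Ullmann etherification (CuI, picolinic acid, K3PO4, DMSO, 90 °C, high dilution) should then close the ring, and the route is rejoined at 21.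

Step 10. Hydride delivery through the chelate may show poor facial selectivity, because a non-chelated pathway can compete and the large ring A substituent may distort the chelate. The fallback replaces substrate control by catalyst control: it sets out from 17, and Noyori transfer hydrogenation with RuCl[(S,S)-TsDPEN](p-cymene), HCO2H–Et3N, rt, should give the (S)-carbinol and return to the route at 18.

Step 13. Over-reduction may occur: once the para phenol is liberated, the benzylic C–OH bond may be hydrogenolysed in competition with the last benzylic C–O cleavages. The fallback shields the carbinol during hydrogenolysis. It sets out from 21: silylation (t-BuMe2SiOTf, 2,6-lutidine, CH2Cl2, 0 °C) should give the silyl ether F4. Hydrogenolysis (H2, 10% Pd/C, EtOAc) should give the triphenol silyl ether F5. Desilylation with Bu4NF buffered with AcOH (THF, 0 °C) should then return to the route at 22.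

Further compounds
F1 | step 11 | Weinreb amide of 11 | CON(C)C(=O)c1cc(Oc2ccc(CCc3cccc(OCc4ccccc4)c3O)cc2)c2OC(c3ccccc3)(c3ccccc3)Oc2c1
F2 | step 11 | 3-bromobenzyl ketone | O=C(Cc1cccc(Br)c1)c1cc(Oc2ccc(CCc3cccc(OCc4ccccc4)c3O)cc2)c2OC(c3ccccc3)(c3ccccc3)Oc2c1
F3 | step 11 | (S)-bromo alcohol | Brc1cccc(c1)C[C@H](O)c1cc(Oc2ccc(CCc3cccc(OCc4ccccc4)c3O)cc2)c2OC(c3ccccc3)(c3ccccc3)Oc2c1
F0 | step 10 | none | none
F4 | step 13 | tert-butyldimethylsilyl ether of 21 | c1cc2cc(c1)C[C@H](O[Si](C)(C)C(C)(C)C)c1cc(Oc3ccc(CCc4cccc(OCc5ccccc5)c4O2)cc3)c3OC(c4ccccc4)(c4ccccc4)Oc3c1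
F5 | step 13 | tert-butyldimethylsilyl ether of 22 | c1cc2cc(c1)C[C@H](O[Si](C)(C)C(C)(C)C)c1cc(Oc3ccc(CCc4cccc(O)c4O2)cc3)c(O)c(O)c1
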